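**Retrosynthetic overview**

- The strategy rests on C2 of the dihydrofuran ring. C2 bears O1, C3 and the CMe2OH carbon; at the acid oxidation level that carbon is the carbonyl of a six-membered aryl lactone onto the ortho-phenol oxygen of the C3 aryl group, which holds C2 cis to the aryl group.
- Endgame: target ⇐ C6 silyl ether of the C1′ ketone ⇐ C1′ carbinol ⇐ MeMgBr opening of the lactone (gives the phenol and CMe2OH).
- Key disconnection: lactone-tethered chiral ammonium ylide adds to the arylidene carbon (C2–C3, lactone ring), then the C7a enolate oxygen displaces the amine (O1–C2, dihydrofuran ring).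
- Arylidene dienol ether ⇐ 2-iodo-3-methoxycyclohexenone + silyl-protected salicylaldehyde (Nozaki–Hiyama–Kishi coupling, 1,4-dehydration); the iodide ⇐ (S)-5-silyloxy-3-methoxycyclohexenone by α′-aldol with 3-phenylpropanal and C6 inversion by kinetic protonation.
- The enone ⇐ all-cis cyclohexane-1,3,5-triol by lipase desymmetrisation. Ring order: carbocycle (from the triol), then lactone and dihydrofuran together in the key step, then the lactone is opened.

Key step: step 14

Remark 1: the lipase is taken to acetylate the (R)-carbinol of the meso-diol; if its preference is the opposite, hydrolysis of the derived meso-diacetate with the same enzyme gives the same monoacetate.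
Remark 2: O-methylquinidine is taken as the pseudoenantiomer that gives the (2R,3S) lactone; O-methylquinine is used if the facial sense is the reverse.

**Route**

Step 1
Reactants: 1 cis,cis-cyclohexane-1,3,5-triol
Product: 2 meso mono-TBS ether
Conditions: TBSCl (1.0 equiv), imidazole, DMF, 0 °C to rt
Reagents that add atoms: tert-butyldimethylsilyl chloride, CC(C)(C)[Si](C)(C)Cl
Why: Statistical monosilylation of a triol with three equivalent hydroxyls gives a meso silyl ether that is separable from bis-ether and recovered triol.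

Step 2
Reactants: 2 meso mono-TBS ether
Product: 3 monoacetate
Conditions: Burkholderia cepacia lipase (Amano PS), vinyl acetate, MTBE, 30 °C
Reagents that add atoms: vinyl acetate, CC(=O)OC=C
Why: Lipase-catalysed enantiotopos-selective transesterification of a meso-1,3-diol, which fixes the absolute configuration of all three ring centres at once.

Step 3
Reactants: 3 monoacetate
Product: 4 acetoxy ketone
Conditions: Dess–Martin periodinane, NaHCO3, CH2Cl2, 0 °C to rt
Reagents that add atoms: none
Why: Buffered Dess–Martin oxidation of the free carbinol; the β-acetoxy ketone is taken on without delay to avoid loss of acetic acid.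

Step 4
Reactants: 4 acetoxy ketone
Product: 6 hydroxy ketal, via acetoxy ketal 5 (not isolated)
Conditions: MeOTMS (3 equiv), TMSOTf (5 mol%), CH2Cl2, −78 °C; then K2CO3, MeOH, −78 °C to rt
Reagents that add atoms: methoxytrimethylsilane, CO[Si](C)(C)C
Why: Noyori ketalisation under aprotic conditions masks the ketone as its dimethyl ketal without touching the TBS ether, and methanolysis then removes the acetate.

Step 5
Reactants: 6 hydroxy ketal
Product: 8 (S)-enone, via keto ketal 7 (not isolated)
Conditions: (COCl)2, DMSO, CH2Cl2, −78 °C; Et3N; then DBU (0.2 equiv), 0 °C to rt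
Reagents that add atoms: none
Why: Swern oxidation followed by E1cB loss of methanol from the β-keto ketal, which can only place the enol ether on the former ketal carbon, so the vinylogous ester forms regiospecifically without passing through the achiral 1,3-dione and C5 is (S) in 8.

Step 6
Reactants: 8 (S)-enone; 9 3-phenylpropanal
Product: 11 trans-aldol adduct, via lithium enolate 10 (not isolated)
Conditions: LDA (1.1 equiv), THF, −78 °C; 9, −78 °C; AcOH, −78 °C
Reagents that add atoms: none
Why: α′-Aldol addition of the kinetic cross-conjugated enolate, in which the aldehyde approaches C6 anti to the C5 silyloxy group (5,6-trans) and the chair Zimmerman–Traxler transition state of the (E)-enolate gives the anti C6/C1′ relationship; the minor C1′ epimer is separated, and C1′ is oxidised later.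

Step 7
Reactants: 11 trans-aldol adduct
Product: 12 trans TES ether
Conditions: TESOTf, 2,6-lutidine, CH2Cl2, −78 °C
Reagents that add atoms: triethylsilyl trifluoromethanesulfonate, CC[Si](CC)(CC)OS(=O)(=O)C(F)(F)F
Why: Silylation of the secondary aldol hydroxyl under non-epimerising conditions blocks retro-aldol and later elimination.

Step 8
Reactants: 12 trans TES ether
Product: 14 cis TES ether, via lithium enolate 13 (not isolated)
Conditions: LDA (1.1 equiv), THF, −78 °C, 20 min; AcOH in THF, −78 °C
Reagents that add atoms: none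
Why: Kinetic protonation of the α′-enolate: A(1,2) strain holds the C5 silyloxy group pseudoaxial and the proton should enter C6 from the opposite face, which turns the side chain cis to the silyloxy group (6S), while the short enolate lifetime at −78 °C limits β-elimination.

Step 9
Reactants: 14 cis TES ether
Product: 15 2-iodo enone
Conditions: N-iodosuccinimide, NaHCO3, CH2Cl2, 0 °C to rt, dark
Reagents that add atoms: N-iodosuccinimide, O=C1CCC(=O)N1I
Why: Electrophilic iodination at C2, the nucleophilic α-carbon of the vinylogous ester.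

Step 10
Reactants: 16 methyl 3-formyl-4-hydroxybenzoate
Product: 17 TIPS-protected aldehyde
Conditions: TIPSCl, imidazole, CH2Cl2, rt
Reagents that add atoms: triisopropylsilyl chloride, CC(C)[Si](Cl)(C(C)C)C(C)C
Why: Silylation of the phenol, which would otherwise quench the organometallic reagent and cyclise onto the later arylidene ketone.

Step 11
Reactants: 15 2-iodo enone; 17 TIPS-protected aldehyde
Product: 18 carbinol
Conditions: CrCl2 (4 equiv), NiCl2 (2 mol%), DMF, rt
Reagents that add atoms: none
Why: Nozaki–Hiyama–Kishi coupling adds the alkenylchromium reagent only to the aldehyde and tolerates the ketone, both esters and the silyl ethers; the new carbinol centre (both epimers) is removed in the next step.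

Step 12
Reactants: 18 carbinol
Product: 20 arylidene dienol ether, via mesylate 19 (not isolated)
Conditions: MsCl, Et3N, CH2Cl2, −20 °C; then DBU (1.2 equiv), −20 to 0 °C
Reagents that add atoms: none
Why: Mesylation and vinylogous 1,4-elimination: ionisation is assisted by the β-methoxy enone, and loss of a C4 proton (the carbinol carbon has no β-hydrogen) gives the cross-conjugated dienol ether, expected as the (E)-isomer with the aryl group away from the ketone.

Step 13
Reactants: 20 arylidene dienol ether; 21 bromoacetyl bromide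
Product: 23 aryl bromoacetate, via phenolate 22 (not isolated)
Conditions: TBAF (1.05 equiv), THF, −78 °C; then 21 (1.3 equiv), −78 to −40 °C
Reagents that add atoms: none
Why: Fluoride cleaves the electron-poor aryl silyl ether far faster than the alkyl silyl ethers, and the phenolate is acylated in situ, so the free o-hydroxyarylidene ketone is never handled and no nucleophilic amine is present that could quaternise the bromoacetate.

Step 14
Reactants: 23 aryl bromoacetate
Product: 25 cis-fused lactone, via ammonium bromide 24 (not isolated)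
Conditions: O-methylquinidine (1.1 equiv), MeCN, rt; then Cs2CO3 (1.5 equiv), 0 °C to rt
Reagents that add atoms: none
Why: Proposed new method: the quinuclidine nitrogen displaces bromide to give 24 and carbonate forms the ester-stabilised ylide, which adds to the arylidene carbon in a 6-exo-trig Michael addition that closes the dihydrocoumarin ring (C2–C3), after which the cross-conjugated dienolate displaces the amine at C2 through its C7a oxygen in a 5-exo-tet closure of the dihydrofuran (O1–C2), leaving the C7a=C3a–C4(OMe)=C5 diene. The closest known reactions are the [4+1] annulations of ammonium and pyridinium ylides with 2-arylidene-1,3-dicarbonyl compounds and o-quinone methides to 2,3-dihydrofurans and the cinchona-mediated intramolecular ammonium-ylide cyclopropanation of enones; the lactone-tethered [4+1] on a mono-ketone dienol ether is the untested extension. C3 is set by the chiral ammonium group, which should direct the ylide to one face of the (E)-arylidene, with the remote C6 and C7 centres expected to give only a matched or mismatched modulation. C2 follows from C3, because the six-membered lactone allows only a cis ring fusion, the ylide carbon is epimerisable, and only the ammonium diastereomer with nitrogen anti to C3a can be displaced with inversion. The step needs O-alkylation to beat C-alkylation at C3a (3-exo-tet closure to a spirocyclopropane) and needs C7a–O to be the only enolate oxygen; the second is fixed because C4 is already a methyl enol ether, and the first is favoured but not guaranteed by the fully substituted enolate carbon, the metal-free ammonium/caesium enolate in acetonitrile and the strain-free cis-fused product. Attack through C5 is excluded by Bredt strain.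

Step 15
Reactants: 25 cis-fused lactone
Product: 27 phenol tertiary alcohol, via methyl ketone 26 (not isolated)
Conditions: MeMgBr (2.6 equiv), LaCl3·2LiCl (0.3 equiv), THF, −78 to −40 °C; aq. NH4Cl
Reagents that add atoms: methylmagnesium bromide, C[Mg]Br
Why: Double Grignard addition to the aryl ester: the first addition expels the phenoxide and gives ketone 26, which reacts again faster than the methyl benzoate (deactivated by the para-phenoxide), and the lanthanum-modified reagent adds faster than it enolises, so C2 keeps its configuration.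

Step 16
Reactants: 27 phenol tertiary alcohol
Product: 28 C1′ alcohol
Conditions: TBAF/AcOH (1:1, 1.3 equiv), THF, 0 °C
Reagents that add atoms: none
Why: Selective fluoride cleavage of the secondary TES ether beside the more hindered TBS ether, under buffered non-acidic conditions because the C6-oxygenated diene is an arene hydrate derivative that aromatises with acid.

Step 17
Reactants: 28 C1′ alcohol
Product: 29 β-silyloxy ketone
Conditions: Dess–Martin periodinane, NaHCO3, CH2Cl2, 0 °C
Reagents that add atoms: none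
Why: Dess–Martin oxidation of the only free secondary alcohol (tertiary alcohol and electron-poor phenol are inert), buffered so that C7 does not epimerise and silanol is not lost from the new β-silyloxy ketone.

Step 18
Reactants: 29 β-silyloxy ketone
Product: 30 CNP0080427.1
Conditions: TBAF/AcOH (1:1.2, 3 equiv), THF, 0 °C to rt
Reagents that add atoms: none
Why: Acetic acid-buffered fluoride desilylation frees the C6 hydroxyl without forming the C7 enolate (no β-elimination to the aromatic benzofuran, no epimerisation) and without acid (no ionisation of the allylic C6–O bond).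

**Compound list**

1 | cis,cis-cyclohexane-1,3,5-triol | O[C@@H]1C[C@H](O)C[C@H](O)C1 | starting material
2 | all-cis-5-[(tert-butyldimethylsilyl)oxy]cyclohexane-1,3-diol (meso) | O[C@@H]1C[C@H](O)C[C@H](O[Si](C)(C)C(C)(C)C)C1 | intermediate
3 | (1R,3S,5S)-3-[(tert-butyldimethylsilyl)oxy]-5-hydroxycyclohexyl acetate | CC(=O)O[C@@H]1C[C@H](O)C[C@H](O[Si](C)(C)C(C)(C)C)C1 | intermediate
4 | (1S,3R)-3-[(tert-butyldimethylsilyl)oxy]-5-oxocyclohexyl acetate | CC(=O)O[C@@H]1CC(=O)C[C@H](O[Si](C)(C)C(C)(C)C)C1 | intermediate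
5 | (1S,5R)-5-[(tert-butyldimethylsilyl)oxy]-3,3-dimethoxycyclohexyl acetate | CC(=O)O[C@@H]1CC(OC)(OC)C[C@H](O[Si](C)(C)C(C)(C)C)C1 | intermediate
6 | (1S,5R)-5-[(tert-butyldimethylsilyl)oxy]-3,3-dimethoxycyclohexan-1-ol | O[C@@H]1CC(OC)(OC)C[C@H](O[Si](C)(C)C(C)(C)C)C1 | intermediate
7 | (5R)-5-[(tert-butyldimethylsilyl)oxy]-3,3-dimethoxycyclohexan-1-one | O=C1CC(OC)(OC)C[C@H](O[Si](C)(C)C(C)(C)C)C1 | intermediate
8 | (5S)-5-[(tert-butyldimethylsilyl)oxy]-3-methoxycyclohex-2-en-1-one | O=C1C=C(OC)C[C@H](O[Si](C)(C)C(C)(C)C)C1 | intermediate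
9 | 3-phenylpropanal | O=CCCc1ccccc1 | starting material
10 | kinetic α′ lithium enolate of 8 (C1–OLi, C1=C6) | [Li]OC1=C[C@@H](O[Si](C)(C)C(C)(C)C)CC(OC)=C1 | intermediate
11 | (5S,6R)-5-[(tert-butyldimethylsilyl)oxy]-6-[(1S)-1-hydroxy-3-phenylpropyl]-3-methoxycyclohex-2-en-1-one (5,6-trans) | O=C1C=C(OC)C[C@H](O[Si](C)(C)C(C)(C)C)[C@H]1[C@@H](O)CCc1ccccc1 | intermediate
12 | (5S,6R)-5-[(tert-butyldimethylsilyl)oxy]-3-methoxy-6-[(1S)-3-phenyl-1-[(triethylsilyl)oxy]propyl]cyclohex-2-en-1-one (5,6-trans) | O=C1C=C(OC)C[C@H](O[Si](C)(C)C(C)(C)C)[C@H]1[C@@H](O[Si](CC)(CC)CC)CCc1ccccc1 | intermediate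
13 | α′ lithium enolate of 12 (C1–OLi, C1=C6) | [Li]OC1=C([C@@H](O[Si](CC)(CC)CC)CCc2ccccc2)[C@@H](O[Si](C)(C)C(C)(C)C)CC(OC)=C1 | intermediate
14 | (5S,6S)-5-[(tert-butyldimethylsilyl)oxy]-3-methoxy-6-[(1S)-3-phenyl-1-[(triethylsilyl)oxy]propyl]cyclohex-2-en-1-one (5,6-cis) | O=C1C=C(OC)C[C@H](O[Si](C)(C)C(C)(C)C)[C@@H]1[C@@H](O[Si](CC)(CC)CC)CCc1ccccc1 | intermediate
15 | (5S,6S)-5-[(tert-butyldimethylsilyl)oxy]-2-iodo-3-methoxy-6-[(1S)-3-phenyl-1-[(triethylsilyl)oxy]propyl]cyclohex-2-en-1-one | O=C1C(I)=C(OC)C[C@H](O[Si](C)(C)C(C)(C)C)[C@@H]1[C@@H](O[Si](CC)(CC)CC)CCc1ccccc1 | intermediate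
16 | methyl 3-formyl-4-hydroxybenzoate | COC(=O)c1ccc(O)c(C=O)c1 | starting material
17 | methyl 3-formyl-4-[(triisopropylsilyl)oxy]benzoate | COC(=O)c1ccc(O[Si](C(C)C)(C(C)C)C(C)C)c(C=O)c1 | intermediate
18 | methyl 3-[hydroxy(enonyl)methyl]-4-[(triisopropylsilyl)oxy]benzoate, enonyl = C2 of 14 (both carbinol epimers) | O=C1C(C(O)c2cc(C(=O)OC)ccc2O[Si](C(C)C)(C(C)C)C(C)C)=C(OC)C[C@H](O[Si](C)(C)C(C)(C)C)[C@@H]1[C@@H](O[Si](CC)(CC)CC)CCc1ccccc1 | intermediate
19 | methanesulfonate of carbinol 18 | O=C1C(C(OS(C)(=O)=O)c2cc(C(=O)OC)ccc2O[Si](C(C)C)(C(C)C)C(C)C)=C(OC)C[C@H](O[Si](C)(C)C(C)(C)C)[C@@H]1[C@@H](O[Si](CC)(CC)CC)CCc1ccccc1 | intermediate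
20 | methyl 3-[(E)-{(4S,5S)-4-[(tert-butyldimethylsilyl)oxy]-2-methoxy-6-oxo-5-[(1S)-3-phenyl-1-[(triethylsilyl)oxy]propyl]cyclohex-2-en-1-ylidene}methyl]-4-[(triisopropylsilyl)oxy]benzoate | COC(=O)c2ccc(O[Si](C(C)C)(C(C)C)C(C)C)c(c2)/C=C1\C(OC)=C[C@H](O[Si](C)(C)C(C)(C)C)[C@H]([C@@H](O[Si](CC)(CC)CC)CCc3ccccc3)C1=O | intermediate
21 | bromoacetyl bromide | O=C(Br)CBr | starting material
22 | tetrabutylammonium phenolate from 20 (aryl O–Si cleaved) | CCCC[N+](CCCC)(CCCC)CCCC.COC(=O)c2ccc([O-])c(c2)/C=C1\C(OC)=C[C@H](O[Si](C)(C)C(C)(C)C)[C@H]([C@@H](O[Si](CC)(CC)CC)CCc3ccccc3)C1=O | intermediate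
23 | methyl 4-(2-bromoacetoxy)-3-[(E)-{(4S,5S)-4-[(tert-butyldimethylsilyl)oxy]-2-methoxy-6-oxo-5-[(1S)-3-phenyl-1-[(triethylsilyl)oxy]propyl]cyclohex-2-en-1-ylidene}methyl]benzoate (key-step precursor) | COC(=O)c2ccc(OC(=O)CBr)c(c2)/C=C1\C(OC)=C[C@H](O[Si](C)(C)C(C)(C)C)[C@H]([C@@H](O[Si](CC)(CC)CC)CCc3ccccc3)C1=O | intermediate
24 | N-(aryloxycarbonylmethyl)-O-methylquinidinium bromide from 23 (quinuclidine N alkylated by the bromoacetate) | COc1ccc2nccc([C@H](OC)[C@H]3C[C@@H]4CC[N+]3(CC(=O)Oc5ccc(cc5/C=C6\C(OC)=C[C@H](O[Si](C)(C)C(C)(C)C)[C@H]([C@@H](O[Si](CC)(CC)CC)CCc7ccccc7)C6=O)C(=O)OC)C[C@@H]4C=C)c2c1.[Br-] | intermediate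
25 | cis-fused dihydrocoumarin–dihydrofuran lactone, methyl ester; benzofuran numbering (2R,3S,6S,7S,1′S): 4-OMe dienol ether, 6-OTBS and 7-[3-phenyl-1-(triethylsilyloxy)propyl] cis to each other and anti to the aryl group (key-step product) | COC(=O)c1ccc2OC(=O)[C@@H]3OC4=C([C@@H]3c2c1)C(OC)=C[C@H](O[Si](C)(C)C(C)(C)C)[C@@H]4[C@@H](O[Si](CC)(CC)CC)CCc5ccccc5 | intermediate
26 | methyl 3-[(2R,3S,6S,7S)-2-acetyl-6-[(tert-butyldimethylsilyl)oxy]-4-methoxy-7-[(1S)-3-phenyl-1-[(triethylsilyl)oxy]propyl]-2,3,6,7-tetrahydro-1-benzofuran-3-yl]-4-hydroxybenzoate (in the flask as its magnesium phenoxide) | COC(=O)c1ccc(O)c([C@H]2C3=C(O[C@H]2C(C)=O)[C@@H]([C@@H](O[Si](CC)(CC)CC)CCc2ccccc2)[C@@H](O[Si](C)(C)C(C)(C)C)C=C3OC)c1 | intermediate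
27 | methyl 3-[(2R,3S,6S,7S)-6-[(tert-butyldimethylsilyl)oxy]-2-(2-hydroxypropan-2-yl)-4-methoxy-7-[(1S)-3-phenyl-1-[(triethylsilyl)oxy]propyl]-2,3,6,7-tetrahydro-1-benzofuran-3-yl]-4-hydroxybenzoate | COC(=O)c1ccc(O)c([C@H]2C3=C(O[C@H]2C(C)(C)O)[C@@H]([C@@H](O[Si](CC)(CC)CC)CCc2ccccc2)[C@@H](O[Si](C)(C)C(C)(C)C)C=C3OC)c1 | intermediate
28 | methyl 3-[(2R,3S,6S,7S)-6-[(tert-butyldimethylsilyl)oxy]-7-[(1S)-1-hydroxy-3-phenylpropyl]-2-(2-hydroxypropan-2-yl)-4-methoxy-2,3,6,7-tetrahydro-1-benzofuran-3-yl]-4-hydroxybenzoate | COC(=O)c1ccc(O)c([C@H]2C3=C(O[C@H]2C(C)(C)O)[C@@H]([C@@H](O)CCc2ccccc2)[C@@H](O[Si](C)(C)C(C)(C)C)C=C3OC)c1 | intermediate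
29 | methyl 3-[(2R,3S,6S,7S)-6-[(tert-butyldimethylsilyl)oxy]-2-(2-hydroxypropan-2-yl)-4-methoxy-7-(3-phenylpropanoyl)-2,3,6,7-tetrahydro-1-benzofuran-3-yl]-4-hydroxybenzoate | COC(=O)c1ccc(O)c([C@H]2C3=C(O[C@H]2C(C)(C)O)[C@@H](C(=O)CCc2ccccc2)[C@@H](O[Si](C)(C)C(C)(C)C)C=C3OC)c1 | intermediate
30 | CNP0080427.1, methyl 4-hydroxy-3-[(2R,3S,6S,7S)-6-hydroxy-2-(2-hydroxypropan-2-yl)-4-methoxy-7-(3-phenylpropanoyl)-2,3,6,7-tetrahydro-1-benzofuran-3-yl]benzoate | COC(=O)c1ccc(O)c([C@H]2C3=C(O[C@H]2C(C)(C)O)[C@@H](C(=O)CCc2ccccc2)[C@@H](O)C=C3OC)c1 | target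

**Step count and risks**

Total step count: 18. Longest linear sequence: 17 steps (steps 1–9 and 11–18); step 10 is the one-step side branch.

Most likely to fail:

1. Step 14 (proposed new method). The dienolate may close through carbon C3a to a spirocyclopropane instead of through oxygen, and the chiral ammonium group may give weak facial control at C3 against the remote ring centres. Fallback, setting out from 23 and returning at 25: brief hydrolysis of the cross-conjugated methyl enol ether (aqueous oxalic acid, THF, 0 °C) should give the 2-arylidenecyclohexane-1,3-dione F1. This is the acceptor class for which ammonium- and pyridinium-ylide [4+1] annulation to fused dihydrofuranones is established. With O-methylquinidine and Cs2CO3 in MeCN it should close through oxygen to the 4-oxo lactone F2; the isomer closed through the other carbonyl oxygen is removed by chromatography. Kinetic enolisation of F2 at C5 (KHMDS, THF–DMPU, −78 °C) and O-methylation with methyl triflate would then give 25.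

2. Step 8. The enolate may lose silanolate (β-elimination, leading to a phenol), or O-protonation followed by unselective ketonisation may leave the inversion at C6 incomplete. Fallback, setting out from 12 and returning at 14: LDA with TMSCl present as an internal quench (THF, −78 °C) should give the silyl dienol ether F3 without a long-lived enolate. PhSeCl (CH2Cl2, −78 °C) should convert it into the α-phenylselanyl ketone F4 (either C6 epimer). Bu3SnH with Et3B/O2 (toluene, −78 °C) then reduces the C–Se bond by hydrogen-atom transfer to the planar α-keto radical from the face anti to the C5 silyloxy group, giving 14.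

3. Step 15. The Grignard reagent may also add to the aryl methyl ester, and the α-alkoxy methyl ketone formed in the flask may enolise, with loss of the cis configuration at C2. Fallback, setting out from 25 and returning at 27: MeNH(OMe)·HCl with i-PrMgCl (THF, −20 °C) should open only the aryl lactone to the Weinreb amide F5. MeMgBr (THF, −78 to 0 °C) stops at the chelated adduct and gives methyl ketone 26 on work-up. The second methyl group is then added with the non-basic, ketone-selective MeTi(Oi-Pr)3 (THF, 0 °C) to give 27.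

**Further compounds**

F1 | step 14 | methyl 4-(2-bromoacetoxy)-3-{[(4S,5S)-4-[(tert-butyldimethylsilyl)oxy]-2,6-dioxo-5-[(1S)-3-phenyl-1-[(triethylsilyl)oxy]propyl]cyclohexylidene]methyl}benzoate | COC(=O)c2ccc(OC(=O)CBr)c(c2)/C=C1\C(=O)C[C@H](O[Si](C)(C)C(C)(C)C)[C@H]([C@@H](O[Si](CC)(CC)CC)CCc3ccccc3)C1=O
F2 | step 14 | 4-oxo analogue of lactone 25 (C4 ketone, C5 methylene; otherwise as 25) | COC(=O)c1ccc2OC(=O)[C@@H]3OC4=C([C@@H]3c2c1)C(=O)C[C@H](O[Si](C)(C)C(C)(C)C)[C@@H]4[C@@H](O[Si](CC)(CC)CC)CCc5ccccc5
F3 | step 8 | trimethylsilyl dienol ether of 12 (C1–OTMS, C1=C6) | C[Si](C)(C)OC1=C([C@@H](O[Si](CC)(CC)CC)CCc2ccccc2)[C@@H](O[Si](C)(C)C(C)(C)C)CC(OC)=C1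
F4 | step 8 | (5S)-5-[(tert-butyldimethylsilyl)oxy]-3-methoxy-6-(phenylselanyl)-6-[(1S)-3-phenyl-1-[(triethylsilyl)oxy]propyl]cyclohex-2-en-1-one (C6 unassigned) | O=C1C=C(OC)C[C@H](O[Si](C)(C)C(C)(C)C)C1([Se]c1ccccc1)[C@@H](O[Si](CC)(CC)CC)CCc1ccccc1
F5 | step 15 | methyl 3-[(2R,3S,6S,7S)-6-[(tert-butyldimethylsilyl)oxy]-4-methoxy-2-[methoxy(methyl)carbamoyl]-7-[(1S)-3-phenyl-1-[(triethylsilyl)oxy]propyl]-2,3,6,7-tetrahydro-1-benzofuran-3-yl]-4-hydroxybenzoate | COC(=O)c1ccc(O)c([C@H]2C3=C(O[C@H]2C(=O)N(C)OC)[C@@H]([C@@H](O[Si](CC)(CC)CC)CCc2ccccc2)[C@@H](O[Si](C)(C)C(C)(C)C)C=C3OC)c1
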